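**Retrosynthetic overview**
1. Target 16 ⇐ acetate 15: the last step is a lipase-catalysed, pH-neutral removal of the 4'-O-acetyl group, so the base-labile 4'-hydroxyflavanone is released without racemisation.
2. 15 ⇐ chromone 7 + arylboronic acid 14: the C2–C1' bond is made by asymmetric 1,4-addition catalysed by [Rh(OH)(cod)]2/(S)-MeO-F12-BIPHEP, which sets the only stereocentre (2S).
3. 7 ⇐ enaminone 6 ⇐ ketone 4 ⇐ 3,4,5-trimethoxyphenol 1 (C-acetylation, formamide acetal, acid cyclisation).
4. 14 ⇐ pinacol boronate 12 ⇐ aryl bromide 10 ⇐ 4-bromo-2-methoxyphenol 8.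
5. Ring order: ring A is bought, ring C (the pyranone) is closed in step 3, ring B is attached in step 7.

Assumption: on chromone 7 the ligand (S)-MeO-F12-BIPHEP, (S)-2,2'-bis[bis(3,4,5-trifluorophenyl)phosphino]-6,6'-dimethoxy-1,1'-biphenyl, induces in the same sense as (S)-biaryl bisphosphines do on cyclic enones and gives 2S; this is confirmed on 15 by chiral HPLC and CD, and the (R)-ligand is used should the opposite sense be found.

**Route**

Step 1
Reactants: 1 3,4,5-trimethoxyphenol; 2 acetic acid
Product: 4 1-(6-hydroxy-2,3,4-trimethoxyphenyl)ethan-1-one, via difluoroboron chelate 3 (not isolated)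
Conditions: BF3·OEt2 (3 equiv), AcOH (solvent), 90 °C, 2 h; then H2O/EtOH, 70 °C
Reagents that add atoms: acetic acid (2), CC(=O)O
Why: BF3-mediated Friedel–Crafts C-acylation (Nencki type, through the O-acetate and a Fries shift) can only go to the two equivalent free positions ortho to the phenol, and the ketone is held as the BF2 chelate 3 until aqueous hydrolysis, which prevents a second acylation.

Step 2
Reactants: 4 1-(6-hydroxy-2,3,4-trimethoxyphenyl)ethan-1-one; 5 N,N-dimethylformamide dimethyl acetal
Product: 6 (E)-3-(dimethylamino)-1-(6-hydroxy-2,3,4-trimethoxyphenyl)prop-2-en-1-one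
Conditions: DMF-DMA (2.5 equiv), toluene, 100 °C, 3 h
Reagents that add atoms: N,N-dimethylformamide dimethyl acetal (5), COC(OC)N(C)C
Why: Enaminone formation (aminomethylenation of the methyl ketone by a formamide acetal) is driven by loss of two molecules of methanol and gives the conjugated, hydrogen-bonded E-enaminone.

Step 3
Reactants: 6 (E)-3-(dimethylamino)-1-(6-hydroxy-2,3,4-trimethoxyphenyl)prop-2-en-1-one
Product: 7 5,6,7-trimethoxy-4H-chromen-4-one
Conditions: conc. HCl (3 equiv), CH2Cl2, 40 °C, 1 h
Reagents that add atoms: none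
Why: Acid-promoted intramolecular oxa-Michael addition–elimination (enaminone-to-chromone cyclisation) lets the phenol add to the protonated vinylogous amide while dimethylamine leaves as its hydrochloride, which closes ring C.

Step 4
Reactants: 8 4-bromo-2-methoxyphenol; 9 acetic anhydride
Product: 10 4-bromo-2-methoxyphenyl acetate
Conditions: Ac2O (1.2 equiv), pyridine (1.5 equiv), DMAP (5 mol %), CH2Cl2, 0 °C to rt
Reagents that add atoms: acetic anhydride (9), CC(=O)OC(C)=O
Why: DMAP-catalysed O-acylation of the phenol is essentially quantitative and installs an ester that tempers the electron-rich ring against protodeboronation later and can be removed at neutral pH.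

Step 5
Reactants: 10 4-bromo-2-methoxyphenyl acetate; 11 bis(pinacolato)diboron
Product: 12 2-methoxy-4-(4,4,5,5-tetramethyl-1,3,2-dioxaborolan-2-yl)phenyl acetate
Conditions: B2pin2 (1.2 equiv), Pd(dppf)Cl2·CH2Cl2 (3 mol %), KOAc (3 equiv), 1,4-dioxane, 85 °C, N2
Reagents that add atoms: bis(pinacolato)diboron (11), CC1(C)OB(OC1(C)C)B1OC(C)(C)C(C)(C)O1
Why: In this Miyaura borylation zerovalent palladium formed from Pd(dppf)Cl2 inserts into the C–Br bond and the acetate-bound palladium transmetalates with B2pin2, while anhydrous KOAc is too weak a base to cleave the aryl acetate.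

Step 6
Reactants: 12 2-methoxy-4-(4,4,5,5-tetramethyl-1,3,2-dioxaborolan-2-yl)phenyl acetate; 13 water
Product: 14 (4-acetoxy-3-methoxyphenyl)boronic acid
Conditions: NaIO4 (3 equiv), THF/H2O (4:1), rt, 30 min; then 1 M HCl (0.7 equiv), rt, 4 h
Reagents that add atoms: water (13), O
Why: Oxidative cleavage of the pinacol unit to acetone by NaIO4 (Malaprade-type glycol cleavage) makes hydrolysis of the boronate irreversible, and the neutral to mildly acidic medium leaves the aryl acetate intact.

Step 7
Reactants: 7 5,6,7-trimethoxy-4H-chromen-4-one; 14 (4-acetoxy-3-methoxyphenyl)boronic acid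
Product: 15 (S)-2-methoxy-4-(5,6,7-trimethoxy-4-oxochroman-2-yl)phenyl acetate
Conditions: [Rh(OH)(cod)]2 (1.5 mol %), (S)-MeO-F12-BIPHEP (3.3 mol %), 14 (2.5 equiv), CH2Cl2/H2O (10:1), 30 °C, 16 h
Reagents that add atoms: none
Why: In this Hayashi–Miyaura asymmetric 1,4-addition the aryl group passes from boron to monovalent rhodium, the Ar–Rh bond inserts across C2=C3 of the chromone on the face left open by the electron-poor (S)-bisphosphine and water protonates the rhodium enolate, which sets C2 as S under base-free conditions that spare the acetate.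

Step 8
Reactants: 15 (S)-2-methoxy-4-(5,6,7-trimethoxy-4-oxochroman-2-yl)phenyl acetate
Product: 16 agecorynin E, (S)-2-(4-hydroxy-3-methoxyphenyl)-5,6,7-trimethoxychroman-4-one
Conditions: immobilised Candida antarctica lipase B (50 wt %), n-BuOH (5 equiv), MTBE/THF (4:1), 40 °C, 24 h; filter, concentrate
Reagents that add atoms: none
Why: In this lipase-catalysed transesterification (alcoholysis) the active-site serine of the lipase takes the acetyl group from the aryl acetate and passes it to n-butanol at neutral pH, so the 4'-phenol is freed without the base that would open ring C by retro-oxa-Michael reaction and racemise C2.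

**Compound list**
1 | 3,4,5-trimethoxyphenol | COc1cc(O)cc(OC)c1OC | starting material
2 | acetic acid | CC(=O)O | starting material
3 | difluoroboron chelate of ketone 4 (O,O-BF2 complex of the 2-hydroxyaryl ketone) | CC1=[O+][B-](F)(F)Oc2cc(OC)c(OC)c(OC)c12 | intermediate
4 | 1-(6-hydroxy-2,3,4-trimethoxyphenyl)ethan-1-one | CC(=O)c1c(O)cc(OC)c(OC)c1OC | intermediate
5 | N,N-dimethylformamide dimethyl acetal | COC(OC)N(C)C | starting material
6 | (E)-3-(dimethylamino)-1-(6-hydroxy-2,3,4-trimethoxyphenyl)prop-2-en-1-one | CN(C)/C=C/C(=O)c1c(O)cc(OC)c(OC)c1OC | intermediate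
7 | 5,6,7-trimethoxy-4H-chromen-4-one | COc1cc2occc(=O)c2c(OC)c1OC | intermediate
8 | 4-bromo-2-methoxyphenol | COc1cc(Br)ccc1O | starting material
9 | acetic anhydride | CC(=O)OC(C)=O | starting material
10 | 4-bromo-2-methoxyphenyl acetate | COc1cc(Br)ccc1OC(C)=O | intermediate
11 | bis(pinacolato)diboron | CC1(C)OB(OC1(C)C)B1OC(C)(C)C(C)(C)O1 | starting material
12 | 2-methoxy-4-(4,4,5,5-tetramethyl-1,3,2-dioxaborolan-2-yl)phenyl acetate | COc1cc(B2OC(C)(C)C(C)(C)O2)ccc1OC(C)=O | intermediate
13 | water | O | starting material
14 | (4-acetoxy-3-methoxyphenyl)boronic acid | COc1cc(B(O)O)ccc1OC(C)=O | intermediate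
15 | (S)-2-methoxy-4-(5,6,7-trimethoxy-4-oxochroman-2-yl)phenyl acetate | COc1cc([C@@H]2CC(=O)c3c(cc(OC)c(OC)c3OC)O2)ccc1OC(C)=O | intermediate
16 | agecorynin E, (S)-2-(4-hydroxy-3-methoxyphenyl)-5,6,7-trimethoxychroman-4-one | COc1cc([C@@H]2CC(=O)c3c(cc(OC)c(OC)c3OC)O2)ccc1O | target

**Step count and risks**

Total step count: 8.
Longest linear sequence: 5 steps (steps 1, 2, 3, 7, 8; the branch through steps 4, 5, 6, 7, 8 is equally long).

Most likely to fail, first: step 7. Three methoxy donors make chromone 7 a sluggish acceptor, boronic acid 14 can protodeboronate, and the ketone of 15 can take a second aryl group by 1,2-addition. The fallback replaces the C-arylation by an organocatalytic asymmetric oxa-Michael ring closure; it sets out from ketone 4 and comes back to the route at 15.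
- Ketone 4 is treated with LiN(SiMe3)2 (3.2 equiv) and Boc2O in THF at −78 °C to give tert-butyl 3-(6-hydroxy-2,3,4-trimethoxyphenyl)-3-oxopropanoate F1.
- Knoevenagel condensation of this β-keto ester with commercial, achiral 4-formyl-2-methoxyphenyl acetate (piperidinium acetate, toluene, removal of water) gives tert-butyl 3-(4-acetoxy-3-methoxyphenyl)-2-(6-hydroxy-2,3,4-trimethoxybenzoyl)prop-2-enoate F2.
- A bifunctional cinchona-alkaloid thiourea (10 mol %, toluene, −25 °C; the quinine- or quinidine-derived pseudo-enantiomer that gives 2S) closes ring C by enantioselective 6-endo oxa-Michael addition to give tert-butyl (2S)-2-(4-acetoxy-3-methoxyphenyl)-5,6,7-trimethoxy-4-oxochromane-3-carboxylate F3.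
- TsOH·H2O in toluene at 80 °C then removes the tert-butyl ester with decarboxylation and delivers 15, which goes on to step 8.

Second: step 6. The NaIO4/HCl cleavage may partly hydrolyse the aryl acetate or oxidise the electron-rich ring, and the free boronic acid can be awkward to isolate. The fallback frees the boron from pinacol through a crystalline trifluoroborate instead of by oxidative diol cleavage; it sets out from 12 and comes back to the route at 14.
- Aqueous KHF2 (4 equiv) in acetone at rt converts 12 into potassium (4-acetoxy-3-methoxyphenyl)trifluoroborate F4, which is freed from pinacol by washing.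
- Me3SiCl (3 equiv) and water in MeCN at rt then hydrolyse this salt to 14.

Third: step 8. The lipase may turn over the bulky, sparingly soluble flavanone acetate 15 too slowly to be practical. The fallback changes the phenol protecting group to a benzyl ether that is removed by hydrogenolysis, equally base-free; it sets out from 8 and comes back to the route at 16.
- Phenol 8 is benzylated (BnBr, K2CO3, acetone, reflux) to 1-(benzyloxy)-4-bromo-2-methoxybenzene F5.
- Bromine–lithium exchange (n-BuLi, THF, −78 °C), B(OiPr)3 and aqueous HCl give (4-(benzyloxy)-3-methoxyphenyl)boronic acid F6.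
- This boronic acid and chromone 7 under the conditions of step 7 give (S)-2-(4-(benzyloxy)-3-methoxyphenyl)-5,6,7-trimethoxychroman-4-one F7.
- Hydrogenolysis of this benzyl ether (H2 1 atm, 10% Pd/C, EtOAc, rt, stopped at full conversion to avoid reduction of the ketone or the benzylic C2–O bond) gives 16.

**Further compounds**
F1 | step 7 | tert-butyl 3-(6-hydroxy-2,3,4-trimethoxyphenyl)-3-oxopropanoate | CC(C)(C)OC(=O)CC(=O)c1c(O)cc(OC)c(OC)c1OC
F2 | step 7 | tert-butyl 3-(4-acetoxy-3-methoxyphenyl)-2-(6-hydroxy-2,3,4-trimethoxybenzoyl)prop-2-enoate (alkene geometry not fixed) | COc1cc(C=C(C(=O)OC(C)(C)C)C(=O)c2c(O)cc(OC)c(OC)c2OC)ccc1OC(C)=O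
F3 | step 7 | tert-butyl (2S)-2-(4-acetoxy-3-methoxyphenyl)-5,6,7-trimethoxy-4-oxochromane-3-carboxylate (C3 epimerisable, not fixed) | COc1cc([C@@H]2C(C(=O)OC(C)(C)C)C(=O)c3c(cc(OC)c(OC)c3OC)O2)ccc1OC(C)=O
F4 | step 6 | potassium (4-acetoxy-3-methoxyphenyl)trifluoroborate | COc1cc([B-](F)(F)F)ccc1OC(C)=O.[K+]
F5 | step 8 | 1-(benzyloxy)-4-bromo-2-methoxybenzene | COc1cc(Br)ccc1OCc1ccccc1
F6 | step 8 | (4-(benzyloxy)-3-methoxyphenyl)boronic acid | COc1cc(B(O)O)ccc1OCc1ccccc1
F7 | step 8 | (S)-2-(4-(benzyloxy)-3-methoxyphenyl)-5,6,7-trimethoxychroman-4-one | COc1cc([C@@H]2CC(=O)c3c(cc(OC)c(OC)c3OC)O2)ccc1OCc1ccccc1
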